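1. The constant I read from the runs was the intake, an average rate at which solid substrate appeared as target and dissolved substrate. In the winter run, these two together, taken up to the 1.50 min reading, averaged 0.0622 M min⁻¹.

| flask | solid substrate | partner | remark | time |
|---|---|---|---|---|
| spring | 0.25 M | 0.375 M | the very flask that is asked about, followed so far |  |
| winter | 0.12 M | 0.375 M | run made earlier |  |
| flask | 0.25 M | 0.375 M |  | 20 min |
- spring (time / min: target / %, dissolved substrate / %): 0.333: 4.2, 5.6; 1.00: 13.5, 7.5; 1.50: 19.1, 9.3; 2.50: 36.8, 11.3; 4.00: 39.5, 8.1; 5.00: 40.0, 8.1; 6.00: 39.7, 7.7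
- winter (time / min: target / %, dissolved substrate / %): 1.00: 39.7, 17.1; 1.50: 62.7, 15.1; 2.50: 67.1, 10.0; 4.00: 67.6, 10.1; 6.00: 67.7, 10.1; 10.0: 67.3, 9.9; 15.0: 67.4, 10.1

(standard deviation of a reading: 0.3 percentage points)
- solid substrate is a solid; its amount is given per volume of the solution
- at the start none of the solid substrate is in solution
- dissolved substrate means what is dissolved; the solid is not counted in it
* the target standing at 20 min, as a percentage of the solid substrate charged
* concentration of dissolved substrate in solution at 20 min, in percent of saturation

2. I took this intake as steady, a zero-order rate, which integrates to a straight line. In the spring flask the charge divided by the intake, the solid's life, came to 4.02 min.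
3. The same division gave 1.93 min for the winter run, whose target read 67.1 % at 2.50 min and 67.4 % at 15.0 min.
4. The second time was the asked 20 min, which is 4.98 lives, so I expected no solid in the flask by then.
5. The highest spring reading was [dissolved substrate] = 0.0283 M, and a later one was 0.0203 M. I took that highest reading as a floor for saturation.
6. I therefore committed to target near 40.0 % and to at most 71.7 % of saturation.
7. The forecast gave 39.8 % and 100 %, with the solution “probably saturated at about 0.020 M”.
8. The flask gave 39.7 % and 12.3 %.

    solid substrate ⇌ dissolved substrate, rate k1*(cs1 - [dissolved substrate]) while solid is left; crystals form when [dissolved substrate] > cs1 (solubility = 0.160 M, k = 0.548 min⁻¹)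
    dissolved substrate + partner ⇌ target (K = 23.7 M⁻¹, k = 14.6 M⁻¹ min⁻¹)
    2 solid substrate → homo dimer (k = 0.0419 M⁻¹ min⁻¹)
    solid substrate + target → side product (k = 8.75 M⁻¹ min⁻¹)

9. My estimated life of 4.02 min ran long for the flask: a steady intake gave 50.2 % of the solid left at 2.00 min, but the flask held 12.6 % then and 0 % at 10.0 min. For a neighbour flask charged with 0.10 M of solid substrate, the same division gave an estimate of 1.61 min, shorter than the 20 min, and its solid substrate stood at 0 % at 20.0 min.

The readings come from a simulation with made-up constants; scatter was added.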